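**Plan**

- Lettering: ring A is the 3,5-dihydroxyphenoxy ring; ring B is the central ring (position 1 bears the oxygen to ring A, position 4 the oxygen to ring C, hydroxyls at positions 2 and 6); ring C is the brominated ring (ether oxygen on position 1, hydroxyls at positions 2, 4 and 6, bromine at position 5).
- Retrosynthesis: first cut the three O–CH3 bonds (two on ring A, one at position 4 of ring C); then the four C–O bonds at positions 2 and 6 of rings B and C, each hydroxyl going back to a formyl group; then the two diaryl ether bonds (oxygen of ring B to position 1 of ring C, oxygen of ring A to position 1 of ring B), both fluoride displacements; last the C–Br bond of ring C and one formyl C–C bond of a fluoro dialdehyde shared by rings B and C.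
- Enabling feature: the hydroxyls at positions 2 and 6 of ring B and of ring C flank the ether carbon (position 1) of each ring, so a pair of ortho formyl groups can activate fluoride at that carbon for SNAr and afterwards be exchanged for oxygen.
- Forward: no ring is built; the three benzene rings come from two purchased arenes. 2-Fluoro-5-methoxyisophthalaldehyde is made and divided into a brominated ring C block and an O-allyl ring B block; ring A is joined to ring B, then the AB unit to ring C; the four aldehydes are oxidised in one operation; the methyl ethers are removed last.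
- Stereochemistry: none to set; the target has no stereocentre.

Key step: step 9

**Route**

Step 1
Reactants: 1 2-fluoro-5-methoxybenzaldehyde
Product: 2 2-(2-fluoro-5-methoxyphenyl)-1,3-dioxolane
Conditions: HOCH2CH2OH, TsOH·H2O (cat.), toluene, reflux, Dean–Stark
Reagents that add atoms: ethylene glycol, OCCO
Why: Acid-catalysed acetalisation with azeotropic removal of water masks the aldehyde as a dioxolane that tolerates the organolithium base of the next step.

Step 2
Reactants: 2 2-(2-fluoro-5-methoxyphenyl)-1,3-dioxolane
Product: 5 2-fluoro-5-methoxybenzene-1,3-dicarbaldehyde, via aryllithium 3 (not isolated), via acetal aldehyde 4 (not isolated)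
Conditions: n-BuLi, PMDTA, THF, −78 °C; DMF, −78 → 0 °C; 2 M HCl, THF, rt
Reagents that add atoms: n-butyllithium, CCCC[Li] (lithium of intermediate 3 only); N,N-dimethylformamide, CN(C)C=O; water, O
Why: Directed ortho-metalation in which the PMDTA-complexed base removes the most acidic ring hydrogen, the one next to fluorine (the selectivity known for 4-fluoroanisole under these conditions), the aryllithium is formylated by DMF at −78 °C before it can lose LiF, and aqueous acid then hydrolyses the dioxolane.

Step 3
Reactants: 5 2-fluoro-5-methoxybenzene-1,3-dicarbaldehyde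
Product: 6 4-bromo-2-fluoro-5-methoxybenzene-1,3-dicarbaldehyde
Conditions: NBS (1.05 equiv), CF3CO2H/H2SO4, rt
Reagents that add atoms: N-bromosuccinimide, O=C1CCC(=O)N1Br
Why: Electrophilic aromatic bromination with acid-activated NBS, in which the only two free ring positions are equivalent and ortho to the methoxy donor, and the first bromine deactivates and shields the ring against a second.

Step 4
Reactants: 5 2-fluoro-5-methoxybenzene-1,3-dicarbaldehyde
Product: 7 2-fluoro-5-hydroxybenzene-1,3-dicarbaldehyde
Conditions: BBr3 (3 equiv), CH2Cl2, −78 → 0 °C; H2O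
Reagents that add atoms: none
Why: Lewis acid-mediated aryl methyl ether cleavage (bromide attacks the O-methyl carbon of the boron-complexed ether), which at low temperature should leave the aryl fluoride and the formyl groups intact.

Step 5
Reactants: 7 2-fluoro-5-hydroxybenzene-1,3-dicarbaldehyde
Product: 8 2-fluoro-5-(prop-2-en-1-yloxy)benzene-1,3-dicarbaldehyde
Conditions: allyl bromide (1.5 equiv), K2CO3, acetone, rt
Reagents that add atoms: allyl bromide, C=CCBr
Why: Williamson etherification of an acidic phenol, run at room temperature with the alkyl halide present from the start so that the weakly nucleophilic phenoxide is alkylated before it can displace fluoride from the product.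

Step 6
Reactants: 8 2-fluoro-5-(prop-2-en-1-yloxy)benzene-1,3-dicarbaldehyde; 9 3,5-dimethoxyphenol
Product: 10 2-(3,5-dimethoxyphenoxy)-5-(prop-2-en-1-yloxy)benzene-1,3-dicarbaldehyde
Conditions: K2CO3, DMF, 60 °C
Reagents that add atoms: none
Why: Nucleophilic aromatic substitution by addition–elimination, the fluoride flanked by two ortho formyl groups being displaced by the phenoxide through a Meisenheimer adduct while the allyl ether is inert.

Step 7
Reactants: 10 2-(3,5-dimethoxyphenoxy)-5-(prop-2-en-1-yloxy)benzene-1,3-dicarbaldehyde
Product: 11 2-(3,5-dimethoxyphenoxy)-5-hydroxybenzene-1,3-dicarbaldehyde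
Conditions: Pd(PPh3)4 (5 mol %), N-methylaniline (3 equiv), THF, rt
Reagents that add atoms: none
Why: Tsuji–Trost-type deallylation in which zerovalent palladium ionises the allyl aryl ether and N-methylaniline captures the allyl fragment, a neutral process that spares the methyl ethers, the diaryl ether and the aldehydes (a secondary aniline forms no stable adduct with them).

Step 8
Reactants: 11 2-(3,5-dimethoxyphenoxy)-5-hydroxybenzene-1,3-dicarbaldehyde; 6 4-bromo-2-fluoro-5-methoxybenzene-1,3-dicarbaldehyde
Product: 12 4-bromo-2-[4-(3,5-dimethoxyphenoxy)-3,5-diformylphenoxy]-5-methoxybenzene-1,3-dicarbaldehyde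
Conditions: K2CO3, DMF, 50 °C, 1:1 stoichiometry
Reagents that add atoms: none
Why: Nucleophilic aromatic substitution in which the fluoride between two formyl groups should leave far faster than the bromide (also ortho/para to formyl groups but a much poorer nucleofuge in addition–elimination and shielded by the neighbouring methoxy group), with equimolar partners and a mild temperature guarding against bromide displacement and aryloxy exchange.

Step 9
Reactants: 12 4-bromo-2-[4-(3,5-dimethoxyphenoxy)-3,5-diformylphenoxy]-5-methoxybenzene-1,3-dicarbaldehyde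
Product: 14 4-bromo-2-[4-(3,5-dimethoxyphenoxy)-3,5-dihydroxyphenoxy]-5-methoxybenzene-1,3-diol, via tetraformate 13 (not isolated)
Conditions: mCPBA (6 equiv), CH2Cl2, 0 °C → rt; aq. Na2S2O3 wash; Et3N (0.5 equiv), degassed MeOH, rt
Reagents that add atoms: 3-chloroperbenzoic acid, O=C(OO)c1cccc(Cl)c1
Why: Each formyl group adds the peracid to give a Criegee adduct, from which the ring carbon migrates to the peroxide oxygen with loss of 3-chlorobenzoate to give an aryl formate, and triethylamine in methanol then transfers the four formyl groups to the solvent. The closest known reaction is the peracid Baeyer–Villiger (Dakin-type) oxidation of ortho-aryloxy- and ortho-alkoxybenzaldehydes, the usual way of turning an SNAr-activating formyl group of a diaryl ether into a hydroxyl; here it has to run four times on one molecule, twice on each of two isophthalaldehyde rings. No ring is closed and no stereocentre is formed. The selectivity needed is aryl over hydride migration at all four sites, and it is secured by the diaryl ether oxygens on position 1 of ring B and of ring C, one of which stands ortho to every formyl group and stabilises the electron-poor migrating carbon, with the 3-chlorobenzoic acid released giving acid assistance to adduct formation and O–O cleavage. Chemoselectivity for the aldehydes over the electron-rich ring A is helped because the new oxygens stay masked as electron-poor formates until the peracid has been destroyed.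

Step 10
Reactants: 14 4-bromo-2-[4-(3,5-dimethoxyphenoxy)-3,5-dihydroxyphenoxy]-5-methoxybenzene-1,3-diol
Product: 15 4-bromo-2-[4-(3,5-dihydroxyphenoxy)-3,5-dihydroxyphenoxy]benzene-1,3,5-triol (CNP0039507.0)
Conditions: BBr3 (12 equiv), CH2Cl2, −78 °C → rt; MeOH then H2O, 0 °C
Reagents that add atoms: none
Why: Lewis acid-mediated cleavage of the three aryl methyl ethers, in which the diaryl ether bonds and the aryl bromide do not react, the excess reagent allows for the four free phenols that bind boron, and the cold quench limits contact of the bromophloroglucinol ring with HBr.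

**Compound list**

1 | 2-fluoro-5-methoxybenzaldehyde | COc1ccc(F)c(C=O)c1 | starting material
2 | 2-(2-fluoro-5-methoxyphenyl)-1,3-dioxolane | COc1ccc(F)c(C2OCCO2)c1 | intermediate
3 | [3-(1,3-dioxolan-2-yl)-2-fluoro-5-methoxyphenyl]lithium | [Li]c1cc(OC)cc(C2OCCO2)c1F | intermediate
4 | 3-(1,3-dioxolan-2-yl)-2-fluoro-5-methoxybenzaldehyde | COc1cc(C=O)c(F)c(C2OCCO2)c1 | intermediate
5 | 2-fluoro-5-methoxybenzene-1,3-dicarbaldehyde | COc1cc(C=O)c(F)c(C=O)c1 | intermediate
6 | 4-bromo-2-fluoro-5-methoxybenzene-1,3-dicarbaldehyde | COc1cc(C=O)c(F)c(C=O)c1Br | intermediate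
7 | 2-fluoro-5-hydroxybenzene-1,3-dicarbaldehyde | O=Cc1cc(O)cc(C=O)c1F | intermediate
8 | 2-fluoro-5-(prop-2-en-1-yloxy)benzene-1,3-dicarbaldehyde | C=CCOc1cc(C=O)c(F)c(C=O)c1 | intermediate
9 | 3,5-dimethoxyphenol | COc1cc(O)cc(OC)c1 | starting material
10 | 2-(3,5-dimethoxyphenoxy)-5-(prop-2-en-1-yloxy)benzene-1,3-dicarbaldehyde | C=CCOc1cc(C=O)c(Oc2cc(OC)cc(OC)c2)c(C=O)c1 | intermediate
11 | 2-(3,5-dimethoxyphenoxy)-5-hydroxybenzene-1,3-dicarbaldehyde | COc1cc(OC)cc(Oc2c(C=O)cc(O)cc2C=O)c1 | intermediate
12 | 4-bromo-2-[4-(3,5-dimethoxyphenoxy)-3,5-diformylphenoxy]-5-methoxybenzene-1,3-dicarbaldehyde | COc1cc(OC)cc(Oc2c(C=O)cc(Oc3c(C=O)cc(OC)c(Br)c3C=O)cc2C=O)c1 | intermediate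
13 | 4-bromo-2-[4-(3,5-dimethoxyphenoxy)-3,5-bis(formyloxy)phenoxy]-5-methoxy-1,3-phenylene diformate | COc1cc(OC)cc(Oc2c(OC=O)cc(Oc3c(OC=O)cc(OC)c(Br)c3OC=O)cc2OC=O)c1 | intermediate
14 | 4-bromo-2-[4-(3,5-dimethoxyphenoxy)-3,5-dihydroxyphenoxy]-5-methoxybenzene-1,3-diol | COc1cc(OC)cc(Oc2c(O)cc(Oc3c(O)cc(OC)c(Br)c3O)cc2O)c1 | intermediate
15 | 4-bromo-2-[4-(3,5-dihydroxyphenoxy)-3,5-dihydroxyphenoxy]benzene-1,3,5-triol (CNP0039507.0) | Oc1cc(O)cc(Oc2c(O)cc(Oc3c(O)cc(O)c(Br)c3O)cc2O)c1 | target

**Step count**

Total: 10 steps. Longest linear sequence: 9 steps (steps 1, 2, 4, 5, 6, 7, 8, 9, 10); step 3 is a one-step branch from 5 that delivers ring C to step 8.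

**Steps most likely to fail**

Step 9. Hydride instead of aryl migration may take over in the Criegee adducts of the most electron-poor formyl groups, those that still have a formyl or formate group meta to them; this would leave carboxylic acids. The fourfold conversion may also stall, or excess peracid may attack ring A. The fallback sets out from 12 and returns at 14, and replaces the aryl-against-hydride contest by aryl against methyl. Addition of MeMgBr (THF, −78 °C) to all four aldehydes should give the tetrakis(1-hydroxyethyl) compound F1 as a mixture of diastereomers, which is of no consequence. Dess–Martin periodinane (CH2Cl2, rt) should oxidise it to the tetraacetyl compound F2. Baeyer–Villiger oxidation of F2 with mCPBA (CH2Cl2, catalytic CF3CO2H), in which aryl migrates in preference to methyl, should give the tetraacetate F3. Methanolysis of F3 (K2CO3, degassed MeOH) should then give 14.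

Step 3. Bromination may stall on a ring that carries two formyl groups and fluorine, or the aldehydes may be oxidised under the strongly acidic conditions needed. The fallback sets out from 7 and returns at 6, and moves the bromination to the far more activated phenol. NBS (1.0 equiv, MeCN, 0 °C) should brominate 7 at one of the two equivalent positions ortho to the hydroxyl to give 4-bromo-2-fluoro-5-hydroxybenzene-1,3-dicarbaldehyde F4. O-Methylation of F4 (MeI, K2CO3, acetone, rt) should then give 6.

Step 2. Metalation may occur at the wrong ring position (between the methoxy group and the dioxolane, or ortho to methoxy), or the ortho-fluoro aryllithium may lose LiF to an aryne before DMF traps it. The fallback sets out from 2 and returns at 5, and replaces deprotonation by a sterically governed C–H borylation followed by a magnesium reagent that does not form an aryne. Iridium-catalysed borylation of 2 ([Ir(OMe)(cod)]2, 4,4'-di-tert-butyl-2,2'-bipyridine, bis(pinacolato)diboron, THF, 70 °C) should take place at the only C–H flanked by nothing larger than fluorine and give the boronate 2-[3-(1,3-dioxolan-2-yl)-2-fluoro-5-methoxyphenyl]-4,4,5,5-tetramethyl-1,3,2-dioxaborolane F5. Iododeboronation (NaI, TsN(Cl)Na, aqueous THF, rt) should convert it into 2-(2-fluoro-3-iodo-5-methoxyphenyl)-1,3-dioxolane F6. Iodine–magnesium exchange (i-PrMgCl·LiCl, THF, −40 °C) should then give the arylmagnesium chloride F7. DMF should convert this into acetal aldehyde 4, and 2 M HCl should hydrolyse 4 to 5.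

**Further compounds**

F1 | step 9 | 1,1',1'',1'''-tetrol obtained from 12 by replacing each CHO by CH(OH)CH3 (mixture of diastereomers) | COc1cc(OC)cc(Oc2c(C(C)O)cc(Oc3c(C(C)O)cc(OC)c(Br)c3C(C)O)cc2C(C)O)c1
F2 | step 9 | tetraacetyl analogue of 12 (each CHO replaced by COCH3) | COc1cc(OC)cc(Oc2c(C(C)=O)cc(Oc3c(C(C)=O)cc(OC)c(Br)c3C(C)=O)cc2C(C)=O)c1
F3 | step 9 | tetraacetate of 14 | COc1cc(OC)cc(Oc2c(OC(C)=O)cc(Oc3c(OC(C)=O)cc(OC)c(Br)c3OC(C)=O)cc2OC(C)=O)c1
F4 | step 3 | 4-bromo-2-fluoro-5-hydroxybenzene-1,3-dicarbaldehyde | O=Cc1cc(O)c(Br)c(C=O)c1F
F5 | step 2 | 2-[3-(1,3-dioxolan-2-yl)-2-fluoro-5-methoxyphenyl]-4,4,5,5-tetramethyl-1,3,2-dioxaborolane | COc1cc(B2OC(C)(C)C(C)(C)O2)c(F)c(C2OCCO2)c1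
F6 | step 2 | 2-(2-fluoro-3-iodo-5-methoxyphenyl)-1,3-dioxolane | COc1cc(I)c(F)c(C2OCCO2)c1
F7 | step 2 | [3-(1,3-dioxolan-2-yl)-2-fluoro-5-methoxyphenyl]magnesium chloride | COc1cc([Mg]Cl)c(F)c(C2OCCO2)c1
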